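The plan excises the C3=C4 etheno bridge of the dimethylpyran ring D by cutting C4–C4a and C2–C3. The key step puts this two-carbon unit back in one operation. A redox-active ester of an open-chain 2-aryloxyisobutyric acid loses CO2 to give the tertiary radical at C2. This radical adds to phenyl vinyl sulfone, an acetylene equivalent. The new radical closes onto the free ring B carbon para to the methoxy group, and sulfinate loss gives the chromene. The step exploits the O1–C2(CH3)2 α-oxy carbon and the electron-rich resorcinol pattern of ring B. The bromochromene then arylates a chromanone. The ring C stereocentre is set by transfer hydrogenation under dynamic kinetic resolution, followed by reoxidation.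

Key step: step 3

Remark: CIP analysis of the target (C4 > C2 > aryl > H) gives S at C3 of the chromanone. Rings B and D carry chromene numbering (O1, C2, C3, C4, C4a to C8a), and rings A and C carry chromanone numbering.

Step 1
Reactants: 1 4-bromo-3-methoxyphenol; 2 acetone; 3 chloroform
Product: 4 2-(4-bromo-3-methoxyphenoxy)-2-methylpropanoic acid
Conditions: NaOH (powder), acetone (also solvent), CHCl3 added at 0 °C, then reflux; aq HCl work-up
Reagents that add atoms: sodium hydroxide [Na+].[OH-]
Why: Bargellini reaction, in which the trichloromethyl anion adds to acetone, the phenoxide captures the resulting electrophile at the tertiary carbon and hydrolysis gives the hindered α-aryloxy acid directly, while the aryl bromide and the methyl ether are inert to base.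

Step 2
Reactants: 4 2-(4-bromo-3-methoxyphenoxy)-2-methylpropanoic acid
Product: 5 1,3-dioxoisoindolin-2-yl 2-(4-bromo-3-methoxyphenoxy)-2-methylpropanoate
Conditions: N-hydroxyphthalimide, DIC, DMAP (cat.), CH2Cl2, rt
Reagents that add atoms: N-hydroxyphthalimide O=C1c2ccccc2C(=O)N1O
Why: Carbodiimide (Steglich-type) esterification turns the acid into a redox-active ester that fragments after uptake of one electron, and no other group of 4 reacts with the activated acid.

Step 3
Reactants: 5 1,3-dioxoisoindolin-2-yl 2-(4-bromo-3-methoxyphenoxy)-2-methylpropanoate; 6 phenyl vinyl sulfone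
Product: 8 6-bromo-7-methoxy-2,2-dimethyl-2H-chromene, via 4-sulfonylchroman 7 (not isolated)
Conditions: 6 (1.5 equiv), fac-Ir(ppy)3 (1 mol %), MeCN, blue LEDs, rt; evaporate; then KOtBu, t-BuOH/THF, 70 °C
Reagents that add atoms: none
Why: Excited fac-Ir(ppy)3 passes one electron to the phthalimide ester of 5, which fragments to CO2, phthalimide anion and the nucleophilic tertiary α-aryloxy radical at C2; this radical adds to the CH2 end of 6 (C2–C3 bond), the electrophilic α-sulfonyl radical at C4 attacks the electron-rich arene (C4–C4a bond), and the cyclohexadienyl radical is oxidised by the tetravalent iridium complex and deprotonated by phthalimide anion to give 7, so the photochemical stage is redox-neutral. The closest known reaction type is the photoredox (4+2) radical annulation of N-hydroxyphthalimide esters of α-aryloxy acids with electron-poor olefins to chromans (Giese addition followed by homolytic aromatic substitution), and the second stage is the known base-induced 1,2-elimination of benzenesulfinate from a benzylic sulfone, which makes 6 an acetylene equivalent and keeps the radical-sensitive C3=C4 bond out of the photochemical stage. Ring D closes by six-membered attack at the ortho carbon (6-endo with respect to the C4a–C8a bond), favoured by the gem-dimethyl effect, while the competing 5-exo ipso attack is unproductive because it could only expel a high-energy alkoxyl radical. The only new stereocentre, C4 of 7, forms as a racemate and is erased by the elimination, so it needs no control. The step needs regioselectivity between the two carbons ortho to the ether oxygen: the carbon between the two oxygens is shielded because the bromine forces the methoxy methyl group to point towards it, so closure should take place at the open carbon para to methoxy. Polarity matching (nucleophilic radical with electron-poor olefin, electrophilic radical with electron-rich arene) holds back oligomerisation of 6, and the aryl bromide lies beyond the reducing power of the excited catalyst.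

Step 4
Reactants: 9 7-hydroxychroman-4-one
Product: 10 7-(triisopropylsilyloxy)chroman-4-one
Conditions: TIPSCl, imidazole, DMF, rt
Reagents that add atoms: triisopropylsilyl chloride CC(C)[Si](Cl)(C(C)C)C(C)C
Why: Standard silylation of the acidic phenol, with the bulky silyl ether chosen because it should resist the phosphate base, the formate medium and the periodinane and can leave under non-basic fluoride conditions.

Step 5
Reactants: 8 6-bromo-7-methoxy-2,2-dimethyl-2H-chromene; 10 7-(triisopropylsilyloxy)chroman-4-one
Product: 11 rac-3-(7-methoxy-2,2-dimethyl-2H-chromen-6-yl)-7-(triisopropylsilyloxy)chroman-4-one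
Conditions: Pd2(dba)3 (2 mol %), XPhos, K3PO4, toluene, 90 °C
Reagents that add atoms: none
Why: Palladium-catalysed ketone α-arylation (Buchwald–Hartwig type), in which the bulky biaryl phosphine promotes oxidative addition of the hindered bromide to zerovalent palladium, the mild insoluble base keeps the enolate of 10 dilute so that the pyranone ring and the silyl ether survive, the ortho-methoxyaryl group blocks a second arylation, and C3 is racemic at this stage.

Step 6
Reactants: 11 rac-3-(7-methoxy-2,2-dimethyl-2H-chromen-6-yl)-7-(triisopropylsilyloxy)chroman-4-one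
Product: 12 (3S,4S)-3-(7-methoxy-2,2-dimethyl-2H-chromen-6-yl)-7-(triisopropylsilyloxy)chroman-4-ol (cis)
Conditions: RuCl[(S,S)-TsDPEN](p-cymene) (2 mol %), HCO2H/Et3N (1:1), EtOAc, 40 °C
Reagents that add atoms: none
Why: Noyori asymmetric transfer hydrogenation with dynamic kinetic resolution, in which triethylamine racemises the acidic C3–H through the enol faster than hydride transfer, the (S,S) catalyst reduces the aryl ketone in its usual sense to set 4S and accepts only the enantiomer whose 3-aryl group lies away from the incoming hydride, so the cis (3S,4S) alcohol should result while the unpolarised chromene C=C is left alone.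

Step 7
Reactants: 12 (3S,4S)-3-(7-methoxy-2,2-dimethyl-2H-chromen-6-yl)-7-(triisopropylsilyloxy)chroman-4-ol
Product: 13 (3S)-3-(7-methoxy-2,2-dimethyl-2H-chromen-6-yl)-7-(triisopropylsilyloxy)chroman-4-one
Conditions: Dess–Martin periodinane, CH2Cl2, 0 °C to rt; neutral work-up
Reagents that add atoms: none
Why: Dess–Martin oxidation under base-free conditions removes the auxiliary C4 stereocentre without enolising the new ketone, so the S configuration at C3 should be kept.

Step 8
Reactants: 13 (3S)-3-(7-methoxy-2,2-dimethyl-2H-chromen-6-yl)-7-(triisopropylsilyloxy)chroman-4-one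
Product: 14 (3S)-7-hydroxy-3-(7-methoxy-2,2-dimethyl-2H-chromen-6-yl)chroman-4-one
Conditions: Et3N·3HF, THF, 0 °C to rt
Reagents that add atoms: none
Why: Fluoride-induced cleavage of the phenolic silyl ether with a weakly acidic amine–HF complex avoids both free base, which would racemise C3, and strong acid, which would attack the chromene.

Compound list
1 | 4-bromo-3-methoxyphenol | COc1cc(O)ccc1Br | starting material
2 | acetone | CC(C)=O | starting material
3 | chloroform | ClC(Cl)Cl | starting material
4 | 2-(4-bromo-3-methoxyphenoxy)-2-methylpropanoic acid | COc1cc(OC(C)(C)C(=O)O)ccc1Br | intermediate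
5 | 1,3-dioxoisoindolin-2-yl 2-(4-bromo-3-methoxyphenoxy)-2-methylpropanoate | COc1cc(OC(C)(C)C(=O)ON2C(=O)c3ccccc3C2=O)ccc1Br | intermediate
6 | phenyl vinyl sulfone | C=CS(=O)(=O)c1ccccc1 | starting material
7 | rac-6-bromo-7-methoxy-2,2-dimethyl-4-(phenylsulfonyl)chromane (not isolated) | COc1cc2c(cc1Br)C(CC(C)(C)O2)S(=O)(=O)c1ccccc1 | intermediate
8 | 6-bromo-7-methoxy-2,2-dimethyl-2H-chromene | COc1cc2c(cc1Br)C=CC(C)(C)O2 | intermediate
9 | 7-hydroxychroman-4-one | O=C1CCOc2cc(O)ccc12 | starting material
10 | 7-(triisopropylsilyloxy)chroman-4-one | O=C1CCOc2cc(O[Si](C(C)C)(C(C)C)C(C)C)ccc12 | intermediate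
11 | rac-3-(7-methoxy-2,2-dimethyl-2H-chromen-6-yl)-7-(triisopropylsilyloxy)chroman-4-one | COc1cc2c(cc1C1COc3cc(O[Si](C(C)C)(C(C)C)C(C)C)ccc3C1=O)C=CC(C)(C)O2 | intermediate
12 | (3S,4S)-3-(7-methoxy-2,2-dimethyl-2H-chromen-6-yl)-7-(triisopropylsilyloxy)chroman-4-ol | COc1cc2c(cc1[C@H]1COc3cc(O[Si](C(C)C)(C(C)C)C(C)C)ccc3[C@H]1O)C=CC(C)(C)O2 | intermediate
13 | (3S)-3-(7-methoxy-2,2-dimethyl-2H-chromen-6-yl)-7-(triisopropylsilyloxy)chroman-4-one | COc1cc2c(cc1[C@H]1COc3cc(O[Si](C(C)C)(C(C)C)C(C)C)ccc3C1=O)C=CC(C)(C)O2 | intermediate
14 | (3S)-7-hydroxy-3-(7-methoxy-2,2-dimethyl-2H-chromen-6-yl)chroman-4-one | COc1cc2c(cc1[C@H]1COc3cc(O)ccc3C1=O)C=CC(C)(C)O2 | target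

Total step count: 8. Longest linear sequence: 7 (steps 1, 2, 3, 5, 6, 7, 8).

Steps most likely to fail

Risk 1 (step 3).
- **What may go wrong:** Closure of the α-sulfonyl radical onto the arene may be slow, so hydrogen abstraction or attack at the carbon between the two oxygens could compete. Sulfinate loss may also stall because the benzylic position is deprotonated instead.
- **Fallback:** It sets out from 1. O-alkylation with 3-chloro-3-methylbut-1-yne (CuCl2 cat., DBU, MeCN, 0 °C) gives 1-bromo-2-methoxy-4-[(2-methylbut-3-yn-2-yl)oxy]benzene F1. Heating F1 in N,N-diethylaniline (about 190 °C) triggers the aromatic Claisen rearrangement and ring-closure cascade of aryl propargyl ethers. The route is rejoined at 8.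

Risk 2 (step 5).
- **What may go wrong:** The base may open the pyranone ring by retro-oxa-Michael reaction or strip the silyl ether. Oxidative addition of the hindered, electron-rich bromide may be slow.
- **Fallback:** It reverses the polarity and sets out from 10 and 8.
  - Bromination of 10 (PhNMe3Br3, THF, 0 °C) gives rac-3-bromo-7-(triisopropylsilyloxy)chroman-4-one F2.
  - Bromine–lithium exchange on 8 (n-BuLi, THF, −78 °C) gives (7-methoxy-2,2-dimethyl-2H-chromen-6-yl)lithium F3.
  - ZnCl2 converts F3 into (7-methoxy-2,2-dimethyl-2H-chromen-6-yl)zinc chloride F4.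
  - A base-free nickel-catalysed Negishi coupling of F2 with F4 (NiCl2(dme), pybox ligand, glyme/THF, −30 °C) rejoins the route at 11.

Risk 3 (step 6).
- **What may go wrong:** Racemisation of the ketone may be too slow relative to hydride transfer. The bulky ortho-methoxyaryl group may also weaken facial discrimination. Either would erode enantiomeric and cis/trans purity.
- **Fallback:** It sets out from 11. Soft enolisation (TMSOTf, Et3N, CH2Cl2, 0 °C) gives {[3-(7-methoxy-2,2-dimethyl-2H-chromen-6-yl)-7-(triisopropylsilyloxy)-2H-chromen-4-yl]oxy}trimethylsilane F5. This is protonated enantioselectively with a catalytic BINOL-derived N-triflyl thiophosphoramide and phenol as the stoichiometric proton source (toluene, low temperature). The catalyst antipode is chosen for the S ketone. The route is rejoined at 13, bypassing 12.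

Further compounds
F1 | step 3 | 1-bromo-2-methoxy-4-[(2-methylbut-3-yn-2-yl)oxy]benzene | COc1cc(OC(C)(C)C#C)ccc1Br
F2 | step 5 | rac-3-bromo-7-(triisopropylsilyloxy)chroman-4-one | O=C1C(Br)COc2cc(O[Si](C(C)C)(C(C)C)C(C)C)ccc12
F3 | step 5 | (7-methoxy-2,2-dimethyl-2H-chromen-6-yl)lithium | COc1cc2c(cc1[Li])C=CC(C)(C)O2
F4 | step 5 | (7-methoxy-2,2-dimethyl-2H-chromen-6-yl)zinc chloride | COc1cc2c(cc1[Zn]Cl)C=CC(C)(C)O2
F5 | step 6 | {[3-(7-methoxy-2,2-dimethyl-2H-chromen-6-yl)-7-(triisopropylsilyloxy)-2H-chromen-4-yl]oxy}trimethylsilane | COc1cc2c(cc1C1=C(O[Si](C)(C)C)c3ccc(O[Si](C(C)C)(C(C)C)C(C)C)cc3OC1)C=CC(C)(C)O2
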